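## Structural features

Isoirigenin is an isoflavone: benzene ring A is fused to a 4-pyranone (ring C), and benzene ring B is joined by the single C3–C1' bond to the carbon next to the C4 carbonyl. Ring A carries hydroxyls at C5 and C7 and a methoxy group at C8, so with O1 it is a 1,2,3,5-tetraoxygenated benzene; ring B carries a hydroxyl at C3' and methoxy groups at C4' and C5'. The target has no stereocentre and no alkene geometry to set; stereocentres appear only transiently in the route. The fragile features are the three free phenols on two electron-rich rings (oxidation), the C2=C3 enol-ether bond of ring C (reducible, opened by hydroxide), and the 5-hydroxy-8-methoxy arrangement, which strong hot acid can isomerise to the 6-methoxy series by ring opening and reclosure on the other ortho oxygen. The real difficulty is regiochemical: two oxygens flank the acyl-bearing carbon of ring A, and only closure through the one next to the methoxy carbon gives the 8-methoxy isomer. The feature used by the key step is the position of ring B on C3 beside C4=O, which is exactly what a 1,2-shift of an aryl group from the β- to the α-carbon of a chalcone delivers; ring B has its 4'-methoxy group para to C1' and is a competent migrating group.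

## Logic of the disconnections

**20 to 19.** The three phenolic O–H bonds of 20 are traced back to three O–CH2Ph bonds. All free phenols are thereby postponed to the last step, and they are released together under neutral conditions that cannot trigger the acid-induced 8- to 6-methoxy isomerisation. The forward step must stop before the C2=C3 bond is saturated.

**19 to 17.** The O1–C2 bond and the C2=C3 unsaturation are disconnected, so that C2 becomes a dimethyl acetal carbon and O1 a free phenol. The heterocycle is reduced to an open-chain 1,2-diaryl ketone and ring closure becomes a simple acetal exchange and elimination. The demand is that ring A of 17 has exactly one free hydroxyl, the one beside the methoxy carbon, and that the acid spares the benzyl ethers.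

**17 to 15.** The C3–C1' bond (α-carbon to ring B) is cut and ring B is returned to the neighbouring β-carbon. This is the reverse of the biosynthetic aryl shift; it traces the 3-aryl connectivity back to an enone that simple aldol chemistry can assemble. The 2'-hydroxyl is left free in 15 on purpose: it is the future O1, and its hydrogen bond to the carbonyl tempers its nucleophilicity. The forward step needs an oxidant that induces aryl migration faster than attack of that oxygen or oxidation of ring A.

**15 to 11 and 13.** The Cα=Cβ bond is cut (reverse aldol condensation). The molecule falls into two aromatic halves of similar size, which makes the route convergent. The forward step is a base-mediated condensation on a hindered, hydrogen-bonded methyl ketone; it must give the E alkene and must not close to a flavanone on work-up.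

**13 to 12 and 2.** The O–CH2Ph bond on ring B is cut. The phenol must be masked because a free, electron-rich phenol would not survive the oxidant of the key step; benzyl is chosen so that it leaves with the ring A groups.

**11 to 8.** The aryl–acetyl C–C bond is cut. The single free hydroxyl of 8 has only one open ortho position, so the acetyl group can be directed there by chelation. The forward acylation must go ortho and not para, under a Lewis acid mild enough for benzyl ethers.

**8 to 7 to 6.** The O–CH2OCH3 bond of 7 and the O–CH3 bond at the central oxygen are cut in turn. The oxygen to be methylated and the oxygen to stay free are neighbours, and unaided selectivity would favour the wrong one (the less hindered, more acidic hydroxyl), so one is masked while the other is methylated. The price is two protecting-group operations.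

**6 to 4.** The aryl C–O bond of the hydroxyl in 6 is exchanged for an aryl C–CHO bond (reverse Baeyer–Villiger). The oxygen is placed at a carbon whose position is fixed by the formyl group of the starting material, which removes any regiochemical question in hydroxylating the ring. The demand is aryl migration without over-oxidation of the ring.

**4 to 3 to 1 and 2.** The O–CH2OCH3 bond and two O–CH2Ph bonds are cut. The hydrogen-bonded ortho hydroxyl of 1 survives dibenzylation and is the one that finally becomes O1, so the differentiation of the ring A oxygens is set in the first step.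

## Other disconnections considered

**Alternative 1:** Ring B itself is removed by cutting C1'–C6' and C2'–C3'. What remains is the chlorocyclobutenone A1 (from a dialkyl squarate) and the chromone A2, which carries an α-stannylvinyl group on C3.

- Forward key step: zerovalent palladium, formed from PdCl2(PhCN)2 and tri(2-furyl)phosphine, would couple A1 with A2 (Stille coupling) to the 4-alkenylcyclobutenone A3. On heating, A3 should open by four-electron electrocyclic ring opening to the dienylketene A4, which should close by six-electron electrocyclisation and tautomerise to the phenol A5.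
- In favour: the ring B pattern is written into A1 and the 3'-hydroxyl appears free. Ring B needs no protecting group and only two benzyl ethers remain to be removed; on this point the alternative is better than the chosen plan. It forms two C–C bonds and a ring in one operation, and regiocontrol in ring B is equal to that of the chosen plan.
- Against: ring B of the target is available intact as 12, so building it atom by atom spends steps where none are needed. A2 would have to be made from the same ketone 11 through a 3-halochromone and an α-selective stannylation, so no ring A work is saved and the acylation risk of step 6 remains. A1 needs a multistep preparation, the electrophilic C2 of the chromone and the ketene A4 are open to nucleophiles, and stoichiometric organotin replaces thallium (no gain in toxicity; the two plans are about equal here).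
- Step economy: clearly longer and more linear than the chosen plan.

**Alternative 2:** The C3–C4 bond is cut with an extra hydroxyl on C3. The 3-hydroxychroman-4-one A6 goes back to the keto aldehyde A7, in which a ring A aldehyde and a ring B aryl ketone are tethered through O1–C2. A7 would come from 8 by ortho-formylation and O-alkylation with the bromo ketone A8.

- Forward key step: a triazolium-derived N-heterocyclic carbene with triethylamine would convert the aldehyde of A7 into a Breslow intermediate that adds to the ketone (six-membered closure) to give racemic A6. Dehydration would then lead to 19.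
- In favour: the reaction is catalytic, metal-free and mild. O1 is fixed by alkylation of the only free phenol, so the 8-methoxy regiochemistry is as secure as in the chosen plan (equal). The aldehyde arises by a mild magnesium-mediated formylation and avoids the Lewis-acid acetylation of step 6; on this point the alternative is better.
- Against: the aldehyde of A7 is flanked by two alkoxy groups and is very electron-rich, which should slow carbene addition. The acceptor is an electron-poor-in-reactivity aryl ketone (electron-rich, weakly electrophilic). The acidic α-protons of the phenacyl ether invite base-induced intramolecular aldol closure to a 2-aroylbenzofuran. The hydroxyl of A6 sits on the α-carbon, so water cannot leave by E1cB and a separate activation and elimination is needed. A8 costs about three steps from 13.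
- Comparison: the stereocentre formed is erased later, as in the chosen plan (equal). The step count would be the same or one to two higher.

**Alternative 3:** The C4–C4a acyl–aryl bond is cut. The protected isoflavone A9 (identical with 19) goes back to the (Z)-3-aryloxy-2-arylacrylic acid A10, in which O1–C2 and C2=C3 already exist.

- Forward key step: trifluoroacetic anhydride would convert A10 into a mixed anhydride that acylates ring A at its only free position ortho to the aryloxy oxygen (intramolecular Friedel–Crafts acylation), closing the pyranone.
- In favour: it gives A9 directly, without a redox step, thallium or a stereocentre. The regiochemistry is unambiguous because the other ortho position carries the methoxy group (equal to the chosen plan). Ring A enters as 8, one step earlier and without the acetylation of step 6 (better on this point). The ring closure at a carbon activated by an ortho and a para benzyloxy group is arguably more predictable than the oxidative rearrangement (better on this point).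
- Against: ring B must be homologated from 13 to the arylacetic ester A11, formylated at the α-carbon, joined to 8 by addition–elimination and saponified, about five operations where the chosen plan needs one. The enol ether of A10 is acid-labile and must have, or reach, the Z geometry. Trifluoroacetic acid set free may erode benzyl ethers on rings this electron-rich.
- Comparison: the total step count would be higher by about two to three, and the uncertainty moves from the key step to the preparation of A10.

Key step: step 9

Remark: 1, 2 and 12 are taken as commercial. The structures of 15 and 17 map atom for atom onto the 8-methoxy pattern of the target and are used without change. The stereocentres in 14, 16, 17 and 18 are racemic and all disappear before the achiral target.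

## Route

Step 1
Reactants: 1 2,4,6-trihydroxybenzaldehyde; 2 benzyl bromide
Product: 3 2,4-bis(benzyloxy)-6-hydroxybenzaldehyde
Conditions: BnBr (2.05 equiv), K2CO3 (2.2 equiv), DMF, 0 °C to rt
Reagents that add atoms: benzyl bromide (2), BrCc1ccccc1
Why: Williamson etherification of the two most acidic and accessible hydroxyls; the 4-OH (para to the formyl group) reacts first and one ortho hydroxyl second, while the last ortho hydroxyl is held in a hydrogen bond to the carbonyl and is left when the bromide is limiting.

Step 2
Reactants: 3 2,4-bis(benzyloxy)-6-hydroxybenzaldehyde
Product: 4 2,4-bis(benzyloxy)-6-(methoxymethoxy)benzaldehyde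
Conditions: NaH, DMF, 0 °C; MOMCl, 0 °C to rt
Reagents that add atoms: chloromethyl methyl ether, COCCl
Why: Irreversible deprotonation breaks the hydrogen bond and the phenoxide is alkylated (Williamson-type SN2); the acetal ether tolerates peracid, base and methyl iodide and is later removed by dilute acid that leaves benzyl and methyl ethers untouched.

Step 3
Reactants: 4 2,4-bis(benzyloxy)-6-(methoxymethoxy)benzaldehyde
Product: 6 2,4-bis(benzyloxy)-6-(methoxymethoxy)phenol, via aryl formate 5 (not isolated)
Conditions: mCPBA (1.2 equiv), CH2Cl2, 0 °C to rt; wash (aq. NaHCO3); then K2CO3 (cat.), MeOH, rt, under argon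
Reagents that add atoms: 3-chloroperoxybenzoic acid, O=C(OO)c1cccc(Cl)c1
Why: Baeyer–Villiger (Dakin-type) oxidation: in the Criegee adduct the 2,4,6-trioxygenated aryl group migrates far better than hydride and gives formate 5, which mild methanolysis converts into the phenol. The new oxygen is thereby placed exactly on the former formyl carbon.

Step 4
Reactants: 6 2,4-bis(benzyloxy)-6-(methoxymethoxy)phenol
Product: 7 1,5-bis(benzyloxy)-2-methoxy-3-(methoxymethoxy)benzene
Conditions: MeI, K2CO3, DMF, rt
Reagents that add atoms: iodomethane, CI
Why: Williamson O-methylation of the only free hydroxyl; the neighbouring oxygen that must later be free is masked, so the methyl group can go nowhere else.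

Step 5
Reactants: 7 1,5-bis(benzyloxy)-2-methoxy-3-(methoxymethoxy)benzene
Product: 8 3,5-bis(benzyloxy)-2-methoxyphenol
Conditions: HCl (3 M aq.), MeOH–THF, 50 °C
Reagents that add atoms: none
Why: Acid-catalysed acetal cleavage; methanol traps the methoxymethyl cation as dimethoxymethane so the electron-rich ring is not alkylated, and aryl benzyl and methyl ethers are stable to dilute HCl at this temperature.

Step 6
Reactants: 8 3,5-bis(benzyloxy)-2-methoxyphenol
Product: 11 1-[4,6-bis(benzyloxy)-2-hydroxy-3-methoxyphenyl]ethan-1-one, via aryl acetate 9 (not isolated), via difluoroboron chelate 10 (not isolated)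
Conditions: Ac2O (1.5 equiv), BF3·OEt2 (3 equiv), CH2Cl2, 0 °C to rt; then NaOAc, MeOH–H2O, 60 °C
Reagents that add atoms: acetic anhydride, CC(=O)OC(C)=O
Why: O-Acetylation followed by BF3-promoted Fries-type Friedel–Crafts acylation; the acyl group ends at the only free position ortho to the hydroxyl, where the product is held as the six-membered chelate 10, whereas the position between the two benzyloxy groups is hindered and offers no chelation. Buffered hydrolysis releases 11, and the low temperature is chosen to spare the benzyl ethers.

Step 7
Reactants: 12 3-hydroxy-4,5-dimethoxybenzaldehyde; 2 benzyl bromide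
Product: 13 3-(benzyloxy)-4,5-dimethoxybenzaldehyde
Conditions: BnBr (1.1 equiv), K2CO3, DMF, rt
Reagents that add atoms: benzyl bromide (2), BrCc1ccccc1
Why: Williamson etherification of the single phenol; the benzyl ether protects ring B against the oxidant of step 9 and leaves with the ring A benzyl groups in step 11.

Step 8
Reactants: 11 1-[4,6-bis(benzyloxy)-2-hydroxy-3-methoxyphenyl]ethan-1-one; 13 3-(benzyloxy)-4,5-dimethoxybenzaldehyde
Product: 15 (E)-1-[4,6-bis(benzyloxy)-2-hydroxy-3-methoxyphenyl]-3-[3-(benzyloxy)-4,5-dimethoxyphenyl]prop-2-en-1-one, via aldol adduct 14 (not isolated)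
Conditions: KOH (50% aq.), EtOH–THF, rt, 24–48 h; then 1 M HCl, 0 °C, to pH 5
Reagents that add atoms: none
Why: Claisen–Schmidt condensation: the enolate of 11 adds to the non-enolisable aldehyde 13 and aldol 14 loses water by E1cB; the E alkene is the thermodynamic product. In strong base the 2'-phenoxide does not close to the flavanone, and the cold, weakly acidic work-up keeps the open form.

Step 9
Reactants: 15 (E)-1-[4,6-bis(benzyloxy)-2-hydroxy-3-methoxyphenyl]-3-[3-(benzyloxy)-4,5-dimethoxyphenyl]prop-2-en-1-one
Product: 17 rac-1-[4,6-bis(benzyloxy)-2-hydroxy-3-methoxyphenyl]-2-[3-(benzyloxy)-4,5-dimethoxyphenyl]-3,3-dimethoxypropan-1-one, via oxythallation adduct 16 (not isolated)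
Conditions: Tl(NO3)3·3H2O (1.2 equiv), MeOH–HC(OMe)3–CH2Cl2, 0 °C to rt; then aq. NaHCO3, filter off TlNO3
Reagents that add atoms: methanol, CO
Why: Electrophilic trivalent thallium adds to the enone C=C of 15 with methanol entering at the benzylic β-carbon (oxythallation), which gives the α-thallated β-methoxy ketone 16. Heterolysis of the weak C–Tl bond, with release of monovalent thallium, is assisted by ring B: it bridges Cβ and Cα as a phenonium ion and ends on Cα, which forms the C3–C1' bond, while Cβ becomes a methoxy-stabilised oxocarbenium ion that a second methanol captures as the dimethyl acetal. The closest known reaction type is the Tl(NO3)3-mediated oxidative rearrangement of 2'-hydroxychalcones to 1,2-diaryl-3,3-dimethoxypropan-1-ones, the laboratory counterpart of the aryl shift of isoflavone biosynthesis; the orthoformate keeps the medium dry so that the acetal and not the aldehyde is formed. No ring is closed, and the one new skeletal bond is C3–C1'. The new stereocentre at the α-carbon has no controlling element, so 17 is racemic; this is of no consequence because the centre becomes sp2 in step 10. The selectivity needed is aryl migration in preference to attack of the 2'-oxygen on the thallated carbon (aurone formation) and to oxidation or nitration of ring A. It is secured by the 4'-methoxy group para to the migrating carbon, by the 2'-hydroxyl being tied into a hydrogen bond with the carbonyl and therefore a poor nucleophile, by the acyl group that deactivates ring A, and by using only a slight excess of oxidant at or below room temperature.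

Step 10
Reactants: 17 rac-1-[4,6-bis(benzyloxy)-2-hydroxy-3-methoxyphenyl]-2-[3-(benzyloxy)-4,5-dimethoxyphenyl]-3,3-dimethoxypropan-1-one
Product: 19 5,7-bis(benzyloxy)-3-[3-(benzyloxy)-4,5-dimethoxyphenyl]-8-methoxy-4H-chromen-4-one, via 2-methoxyisoflavanone 18 (not isolated)
Conditions: HCl (10% aq.), MeOH–THF, 60 °C
Reagents that add atoms: none
Why: Acid ionises the dimethyl acetal to an oxocarbenium ion that the only free phenol captures (6-exo-trig closure, acetal exchange) to give 18, and acid-catalysed β-elimination of methanol through the enol gives the conjugated chromone. Because the other ortho oxygen is a benzyl ether, closure can only give the 8-methoxy isomer, and the racemic stereocentre at C3 disappears.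

Step 11
Reactants: 19 5,7-bis(benzyloxy)-3-[3-(benzyloxy)-4,5-dimethoxyphenyl]-8-methoxy-4H-chromen-4-one
Product: 20 isoirigenin, 5,7-dihydroxy-3-(3-hydroxy-4,5-dimethoxyphenyl)-8-methoxy-4H-chromen-4-one
Conditions: H2 (1 atm), 10% Pd/C, THF–MeOH, rt
Reagents that add atoms: none
Why: Catalytic hydrogenolysis of the three benzylic C–O bonds; the chromone C2=C3 bond is a vinylogous ester that is reduced much more slowly, so the reaction is stopped when hydrogen uptake ceases. Neutral conditions avoid acid-induced isomerisation of the 5-hydroxy-8-methoxy chromone.

## Compound list

1 | 2,4,6-trihydroxybenzaldehyde | O=Cc1c(O)cc(O)cc1O | starting material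
2 | benzyl bromide | BrCc1ccccc1 | starting material
3 | 2,4-bis(benzyloxy)-6-hydroxybenzaldehyde | O=Cc1c(O)cc(OCc2ccccc2)cc1OCc1ccccc1 | intermediate
4 | 2,4-bis(benzyloxy)-6-(methoxymethoxy)benzaldehyde | O=Cc1c(OCOC)cc(OCc2ccccc2)cc1OCc1ccccc1 | intermediate
5 | 2,4-bis(benzyloxy)-6-(methoxymethoxy)phenyl formate (formed in step 3, not isolated) | O=COc1c(OCOC)cc(OCc2ccccc2)cc1OCc1ccccc1 | intermediate
6 | 2,4-bis(benzyloxy)-6-(methoxymethoxy)phenol | Oc1c(OCOC)cc(OCc2ccccc2)cc1OCc1ccccc1 | intermediate
7 | 1,5-bis(benzyloxy)-2-methoxy-3-(methoxymethoxy)benzene | COc1c(OCOC)cc(OCc2ccccc2)cc1OCc1ccccc1 | intermediate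
8 | 3,5-bis(benzyloxy)-2-methoxyphenol | COc1c(O)cc(OCc2ccccc2)cc1OCc1ccccc1 | intermediate
9 | 3,5-bis(benzyloxy)-2-methoxyphenyl acetate (formed in step 6, not isolated) | COc1c(OC(C)=O)cc(OCc2ccccc2)cc1OCc1ccccc1 | intermediate
10 | difluoroboron chelate of 11, 5,7-bis(benzyloxy)-2,2-difluoro-8-methoxy-4-methyl-1,3,2-benzodioxaborinine (formed in step 6, not isolated) | CC1=[O+][B-](F)(F)Oc2c(OC)c(OCc3ccccc3)cc(OCc3ccccc3)c21 | intermediate
11 | 1-[4,6-bis(benzyloxy)-2-hydroxy-3-methoxyphenyl]ethan-1-one | CC(=O)c1c(O)c(OC)c(OCc2ccccc2)cc1OCc1ccccc1 | intermediate
12 | 3-hydroxy-4,5-dimethoxybenzaldehyde | COc1cc(C=O)cc(O)c1OC | starting material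
13 | 3-(benzyloxy)-4,5-dimethoxybenzaldehyde | COc1cc(C=O)cc(OCc2ccccc2)c1OC | intermediate
14 | rac-1-[4,6-bis(benzyloxy)-2-hydroxy-3-methoxyphenyl]-3-[3-(benzyloxy)-4,5-dimethoxyphenyl]-3-hydroxypropan-1-one (formed in step 8, not isolated) | COc1c(O)c(C(=O)CC(O)c2cc(OC)c(OC)c(OCc3ccccc3)c2)c(OCc2ccccc2)cc1OCc1ccccc1 | intermediate
15 | (E)-1-[4,6-bis(benzyloxy)-2-hydroxy-3-methoxyphenyl]-3-[3-(benzyloxy)-4,5-dimethoxyphenyl]prop-2-en-1-one | COc1c(O)c(C(=O)/C=C/c2cc(OC)c(OC)c(OCc3ccccc3)c2)c(OCc2ccccc2)cc1OCc1ccccc1 | intermediate
16 | 1-[4,6-bis(benzyloxy)-2-hydroxy-3-methoxyphenyl]-3-[3-(benzyloxy)-4,5-dimethoxyphenyl]-3-methoxy-2-[bis(nitrooxy)thallanyl]propan-1-one, racemic (formed in step 9, not isolated) | COc1c(O)c(C(=O)C([Tl](O[N+](=O)[O-])O[N+](=O)[O-])C(OC)c2cc(OC)c(OC)c(OCc3ccccc3)c2)c(OCc2ccccc2)cc1OCc1ccccc1 | intermediate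
17 | rac-1-[4,6-bis(benzyloxy)-2-hydroxy-3-methoxyphenyl]-2-[3-(benzyloxy)-4,5-dimethoxyphenyl]-3,3-dimethoxypropan-1-one | COc1c(O)c(C(=O)C(C(OC)OC)c2cc(OC)c(OC)c(OCc3ccccc3)c2)c(OCc2ccccc2)cc1OCc1ccccc1 | intermediate
18 | 5,7-bis(benzyloxy)-3-[3-(benzyloxy)-4,5-dimethoxyphenyl]-2,8-dimethoxychroman-4-one, racemic diastereomer mixture (formed in step 10, not isolated) | COC1Oc2c(OC)c(OCc3ccccc3)cc(OCc3ccccc3)c2C(=O)C1c1cc(OC)c(OC)c(OCc2ccccc2)c1 | intermediate
19 | 5,7-bis(benzyloxy)-3-[3-(benzyloxy)-4,5-dimethoxyphenyl]-8-methoxy-4H-chromen-4-one | COc1cc(-c2coc3c(OC)c(OCc4ccccc4)cc(OCc4ccccc4)c3c2=O)cc(OCc2ccccc2)c1OC | intermediate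
20 | isoirigenin, 5,7-dihydroxy-3-(3-hydroxy-4,5-dimethoxyphenyl)-8-methoxy-4H-chromen-4-one | COc1cc(-c2coc3c(OC)c(O)cc(O)c3c2=O)cc(O)c1OC | target

## Step count and least certain steps

Total step count: 11. Longest linear sequence: 10 steps (steps 1 to 6 and 8 to 11); step 7 is a one-step side branch.

**Step 9 (key step).** The most likely failure is oxidation or nitration of ring A, or attack of the 2'-oxygen on the thallated carbon, outrunning aryl migration. The reason is that the 4'-methoxy group of ring B is flanked by two alkoxy groups and is twisted out of conjugation, so it donates less than in a simple 4-methoxyphenyl group. The nitric acid set free may also start premature ring closure; that is harmless but lowers the recovery of 17.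
Fallback: from 15, closure of the 2'-oxygen onto the enone (NaOAc, EtOH, reflux; intramolecular oxa-Michael addition) should give the flavanone rac-5,7-bis(benzyloxy)-2-[3-(benzyloxy)-4,5-dimethoxyphenyl]-8-methoxychroman-4-one F1. Oxidative 2,3-aryl migration of F1 with the trivalent iodine reagent PhI(OAc)2 and catalytic H2SO4 in HC(OMe)3, a known conversion of flavanones into isoflavones, should lead directly to 19, where the route is rejoined. The ring oxygen is already alkylated in F1, so aurone formation is excluded, and thallium is avoided.

**Step 6.** The most likely failure is loss of a benzyl group under the Lewis acid, above all the one that ends ortho to the new carbonyl, together with some acylation at the position between the two benzyloxy groups. The cause is that ethers on a ring this electron-rich are good leaving groups once boron is coordinated.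
Fallback: from 8, magnesium-mediated ortho-formylation (MgCl2, Et3N, paraformaldehyde, MeCN, reflux; Casnati–Skattebøl reaction), which can only reach the single free ortho position, should give 4,6-bis(benzyloxy)-2-hydroxy-3-methoxybenzaldehyde F2. Addition of MeMgBr (3 equiv, THF, 0 °C) should give rac-3,5-bis(benzyloxy)-2-(1-hydroxyethyl)-6-methoxyphenol F3, and oxidation of the benzylic alcohol with MnO2 (CH2Cl2, rt) should return 11. This costs two more steps but uses no Lewis acid.

**Step 1.** The most likely failure is poor control of the degree of benzylation (mono-, di- and tri-ethers together) with some C-benzylation, because the phloroglucinol phenoxide is ambident and the three hydroxyls differ only moderately in reactivity.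
Fallback: from 1, exhaustive benzylation (BnBr in excess, K2CO3, DMF, 60 °C) should give 2,4,6-tris(benzyloxy)benzaldehyde F4. Chelation-controlled removal of one benzyl group ortho to the formyl group with MgBr2·OEt2 (toluene–Et2O, reflux) should return 3; the magnesium phenoxide chelate that forms deactivates the second ortho ether.

**Step 11.** The most likely failure is saturation of the C2=C3 bond (over-reduction to the isoflavanone) while the last, hindered benzyl ether is still being cleaved, because debenzylation at the 5-position next to the carbonyl tends to be slow.
Fallback: from 19, non-reductive debenzylation with BCl3 and pentamethylbenzene as cation scavenger (CH2Cl2, −78 °C) should give 20 directly, with no new intermediate. The low temperature is needed to keep the methyl ethers next to the freed hydroxyls intact.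

## Further compounds

F1 | step 9 | rac-5,7-bis(benzyloxy)-2-[3-(benzyloxy)-4,5-dimethoxyphenyl]-8-methoxychroman-4-one | COc1cc(C2CC(=O)c3c(OCc4ccccc4)cc(OCc4ccccc4)c(OC)c3O2)cc(OCc2ccccc2)c1OC
F2 | step 6 | 4,6-bis(benzyloxy)-2-hydroxy-3-methoxybenzaldehyde | O=Cc1c(O)c(OC)c(OCc2ccccc2)cc1OCc1ccccc1
F3 | step 6 | rac-3,5-bis(benzyloxy)-2-(1-hydroxyethyl)-6-methoxyphenol | CC(O)c1c(O)c(OC)c(OCc2ccccc2)cc1OCc1ccccc1
F4 | step 1 | 2,4,6-tris(benzyloxy)benzaldehyde | O=Cc1c(OCc2ccccc2)cc(OCc2ccccc2)cc1OCc1ccccc1
F0 | step 11 | none | none
A1 | alternative 1 | 4-chloro-2,3-dimethoxycyclobut-2-en-1-one | COC1=C(OC)C(Cl)C1=O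
A2 | alternative 1 | 5,7-bis(benzyloxy)-8-methoxy-3-[1-(tributylstannyl)ethenyl]-4H-chromen-4-one | CCCC[Sn](CCCC)(CCCC)C(=C)c1coc2c(OC)c(OCc3ccccc3)cc(OCc3ccccc3)c2c1=O
A3 | alternative 1 | rac-4-{1-[5,7-bis(benzyloxy)-8-methoxy-4-oxo-4H-chromen-3-yl]ethenyl}-2,3-dimethoxycyclobut-2-en-1-one | COC1=C(OC)C(C(=C)c2coc3c(OC)c(OCc4ccccc4)cc(OCc4ccccc4)c3c2=O)C1=O
A4 | alternative 1 | 5-[5,7-bis(benzyloxy)-8-methoxy-4-oxo-4H-chromen-3-yl]-2,3-dimethoxyhexa-1,3,5-trien-1-one (dienylketene) | COC(=C=O)C(OC)=CC(=C)c1coc2c(OC)c(OCc3ccccc3)cc(OCc3ccccc3)c2c1=O
A5 | alternative 1 | 5,7-bis(benzyloxy)-3-(3-hydroxy-4,5-dimethoxyphenyl)-8-methoxy-4H-chromen-4-one | COc1cc(-c2coc3c(OC)c(OCc4ccccc4)cc(OCc4ccccc4)c3c2=O)cc(O)c1OC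
A6 | alternative 2 | rac-5,7-bis(benzyloxy)-3-[3-(benzyloxy)-4,5-dimethoxyphenyl]-3-hydroxy-8-methoxychroman-4-one | COc1cc(C2(O)COc3c(OC)c(OCc4ccccc4)cc(OCc4ccccc4)c3C2=O)cc(OCc2ccccc2)c1OC
A7 | alternative 2 | 4,6-bis(benzyloxy)-2-{2-[3-(benzyloxy)-4,5-dimethoxyphenyl]-2-oxoethoxy}-3-methoxybenzaldehyde | COc1c(OCC(=O)c2cc(OC)c(OC)c(OCc3ccccc3)c2)c(C=O)c(OCc2ccccc2)cc1OCc1ccccc1
A8 | alternative 2 | 1-[3-(benzyloxy)-4,5-dimethoxyphenyl]-2-bromoethan-1-one | COc1cc(C(=O)CBr)cc(OCc2ccccc2)c1OC
A9 | alternative 3 | 5,7-bis(benzyloxy)-3-[3-(benzyloxy)-4,5-dimethoxyphenyl]-8-methoxy-4H-chromen-4-one (identical with 19) | COc1cc(-c2coc3c(OC)c(OCc4ccccc4)cc(OCc4ccccc4)c3c2=O)cc(OCc2ccccc2)c1OC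
A10 | alternative 3 | (Z)-3-[3,5-bis(benzyloxy)-2-methoxyphenoxy]-2-[3-(benzyloxy)-4,5-dimethoxyphenyl]prop-2-enoic acid | COc1c(O/C=C(\C(=O)O)c2cc(OC)c(OC)c(OCc3ccccc3)c2)cc(OCc2ccccc2)cc1OCc1ccccc1
A11 | alternative 3 | methyl 2-[3-(benzyloxy)-4,5-dimethoxyphenyl]acetate | COC(=O)Cc1cc(OC)c(OC)c(OCc2ccccc2)c1
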